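## Retrosynthetic overview

1. Schizolaenone C (21) comes from its tetra-MOM ether 20 by acidic unmasking in the last step.
2. Ring C is the only ring to be made (rings A and B are bought as arenes). It comes from the acyclic diazoketone 17 in one flask: the Wolff shift of C2 makes C2–C3, and the ketene carbon (C4) then acylates ring A to make C4–C4a.
3. 17 comes from the O-aryl mandelic acid 15 and CH2N2; the O1–C2 bond comes from Mitsunobu inversion of the (S)-mandelate 13 by phenol 7.
4. 7 comes from phloroglucinol (mono-TIPS, bis-MOM, lithiation between the MOM groups, geranyl bromide); 13 comes from 5-bromoresorcinol (aryllithium + dimethyl oxalate, asymmetric transfer hydrogenation).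
5. Enabling feature: C2 carries O1, ring B and one carbon, so O1–C2(ring B)–C is a mandelic acid whose carboxyl carbon becomes C4 once C3 is slipped in between. In ring A, O1 lies para to the geranylated C6, so the two carbons ortho to O1 (C4a and C8) are equivalent and each is ortho/para to three oxygens; closure can only give the 6-geranyl-5,7-dioxygenated chromanone.

Key step: step 11

Remark: in step 7 the sense of induction is taken from the usual model for this catalyst class; should the (R)-hydroxy ester form instead, the (S,S)-catalyst is used and nothing else changes. "Geranyl" below means (2E)-3,7-dimethylocta-2,6-dien-1-yl.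

## Route

Step 1
Reactants: 1 phloroglucinol (benzene-1,3,5-triol)
Product: 2 5-(triisopropylsilyloxy)benzene-1,3-diol
Conditions: TIPSCl (1 equiv), 1 (3 equiv), imidazole, DMF, 0 → 23 °C
Reagents that add atoms: chlorotriisopropylsilane, CC(C)[Si](Cl)(C(C)C)C(C)C
Why: Silyl ether formation on a symmetric triol used in excess, so the bulky silyl chloride should stop at the mono-ether and the water-soluble triol is washed out.

Step 2
Reactants: 2 5-(triisopropylsilyloxy)benzene-1,3-diol
Product: 3 [3,5-bis(methoxymethoxy)phenoxy]triisopropylsilane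
Conditions: MOMCl (2.5 equiv), iPr2NEt, CH2Cl2, 0 → 23 °C
Reagents that add atoms: chloromethyl methyl ether, COCCl
Why: MOM protection (O-alkylation by the α-chloro ether) of both free phenols; the hindered aryl TIPS ether should survive the amine base.

Step 3
Reactants: 3 [3,5-bis(methoxymethoxy)phenoxy]triisopropylsilane; 4 geranyl bromide
Product: 6 triisopropyl[4-geranyl-3,5-bis(methoxymethoxy)phenoxy]silane, via aryllithium 5 (not isolated)
Conditions: n-BuLi, THF, 0 °C; then CuI (10 mol %), 4, −78 → 0 °C
Reagents that add atoms: none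
Why: Directed ortho-metalation at the carbon flanked by the two MOM ethers (the TIPS ether is a poor director and lies para), then copper-catalysed SN2 allylation by the primary allylic bromide, which should keep the E-geometry.

Step 4
Reactants: 6 triisopropyl[4-geranyl-3,5-bis(methoxymethoxy)phenoxy]silane
Product: 7 4-geranyl-3,5-bis(methoxymethoxy)phenol
Conditions: Bu4NF, AcOH (1 equiv), THF, 0 → 23 °C
Reagents that add atoms: none
Why: Fluoride desilylation of the aryl TIPS ether, buffered with acetic acid; MOM ethers and the diene are inert.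

Step 5
Reactants: 8 5-bromoresorcinol (5-bromobenzene-1,3-diol)
Product: 9 1-bromo-3,5-bis(methoxymethoxy)benzene
Conditions: MOMCl (2.5 equiv), iPr2NEt, CH2Cl2, 0 → 23 °C
Reagents that add atoms: chloromethyl methyl ether, COCCl
Why: MOM protection of both phenols under mild amine-base conditions.

Step 6
Reactants: 9 1-bromo-3,5-bis(methoxymethoxy)benzene; 10 dimethyl oxalate
Product: 12 methyl 2-[3,5-bis(methoxymethoxy)phenyl]-2-oxoacetate, via aryllithium 11 (not isolated)
Conditions: n-BuLi, THF, −78 °C; cannulated into 10 (3 equiv), THF, −78 °C; AcOH quench at −78 °C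
Reagents that add atoms: none
Why: Bromine–lithium exchange (faster than ortho-lithiation at −78 °C) followed by acylation of the aryllithium by excess oxalate under inverse addition, which should stop at the α-keto ester because the tetrahedral adduct persists until the quench.

Step 7
Reactants: 12 methyl 2-[3,5-bis(methoxymethoxy)phenyl]-2-oxoacetate
Product: 13 methyl (2S)-2-[3,5-bis(methoxymethoxy)phenyl]-2-hydroxyacetate
Conditions: RuCl(p-cymene)[(R,R)-TsDPEN] (1 mol %), HCO2H/Et3N (5:2), CH2Cl2, 25 °C
Reagents that add atoms: none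
Why: Noyori asymmetric transfer hydrogenation of an aryl α-keto ester; hydride goes to the face fixed by the CH/π contact between ring B and the η6-arene of the catalyst, which for the (R,R)-catalyst should give the (S)-hydroxy ester and so sets the stereocentre that becomes C2.

Step 8
Reactants: 7 4-geranyl-3,5-bis(methoxymethoxy)phenol; 13 methyl (2S)-2-[3,5-bis(methoxymethoxy)phenyl]-2-hydroxyacetate
Product: 14 methyl (2R)-2-[3,5-bis(methoxymethoxy)phenyl]-2-[4-geranyl-3,5-bis(methoxymethoxy)phenoxy]acetate
Conditions: PPh3, DIAD, PhMe, 0 → 23 °C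
Reagents that add atoms: none
Why: Mitsunobu etherification of an α-hydroxy ester by a phenol, an SN2 displacement of the alkoxyphosphonium with inversion ((S) to (R)) that forms O1–C2; the meta-oxygenated ring B does not stabilise a benzylic cation, which should hold the SN2 course.

Step 9
Reactants: 14 methyl (2R)-2-[3,5-bis(methoxymethoxy)phenyl]-2-[4-geranyl-3,5-bis(methoxymethoxy)phenoxy]acetate
Product: 15 (2R)-2-[3,5-bis(methoxymethoxy)phenyl]-2-[4-geranyl-3,5-bis(methoxymethoxy)phenoxy]acetic acid
Conditions: LiOH, THF/H2O (3:1), 0 °C; then 0.5 M HCl to pH 3–4 at 0 °C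
Reagents that add atoms: lithium hydroxide, [Li+].[OH-]
Why: Saponification of the methyl ester at 0 °C should outrun enolisation of the α-aryloxy ester, so the stereocentre should hold; MOM ethers tolerate base and a brief cold acidification.

Step 10
Reactants: 15 (2R)-2-[3,5-bis(methoxymethoxy)phenyl]-2-[4-geranyl-3,5-bis(methoxymethoxy)phenoxy]acetic acid
Product: 17 (3R)-1-diazo-3-[3,5-bis(methoxymethoxy)phenyl]-3-[4-geranyl-3,5-bis(methoxymethoxy)phenoxy]propan-2-one, via acid chloride 16 (not isolated)
Conditions: Me2C=C(Cl)NMe2 (1.1 equiv), CH2Cl2, 0 °C; then added to CH2N2 (3 equiv), Et2O, 0 °C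
Reagents that add atoms: diazomethane, C=[N+]=[N-]
Why: First stage of the Arndt–Eistert sequence: neutral acid chloride formation with the α-chloroenamine (no amine base, so the α-aryl acid chloride should not enolise or form a ketene), then C-acylation of diazomethane, whose excess takes up the HCl; C2 is untouched.

Step 11
Reactants: 17 (3R)-1-diazo-3-[3,5-bis(methoxymethoxy)phenyl]-3-[4-geranyl-3,5-bis(methoxymethoxy)phenoxy]propan-2-one
Product: 20 (2S)-2-[3,5-bis(methoxymethoxy)phenyl]-6-geranyl-5,7-bis(methoxymethoxy)-2,3-dihydro-4H-chromen-4-one, via ketene 18 (not isolated), via mixed trifluoroacetic anhydride 19 (not isolated)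
Conditions: hν (365 nm LED), CH2Cl2 (0.01 M), −40 °C; lamp off, then CF3CO2H (1.5 equiv), −40 → 23 °C
Reagents that add atoms: none
Why: Proposed new method: photochemical Wolff rearrangement of 17 should move C2, with its three other substituents untouched, from the acyl carbon to the carbene carbon with retention (as in the Arndt–Eistert homologation of α-amino and α-alkoxy acids), which forms C2–C3 and gives ketene 18; trifluoroacetic acid then adds to the ketene to give the mixed anhydride 19, which acylates ring A at a carbon ortho to O1 to form C4–C4a and return the acid. The closest known reactions are the Wolff rearrangement with capture of the ketene by a carboxylic acid to give an anhydride, and the trifluoroacetic anhydride-mediated closure of 3-aryloxypropanoic acids to chroman-4-ones; new is their fusion, so that the arene and not an outside nucleophile ends the Wolff cascade. Ring C closes as a 6-exo-trig Friedel–Crafts acylation. No new stereocentre is made: C2 comes from 13, is inverted once in step 8 and migrates here with retention, so the (3R)-diazoketone gives the (2S)-chromanone (the descriptor changes only because the CIP rank of the carbon neighbour changes). The selectivity needed is ring A over ring B (chromanone against indanone); it should be secured by the attacked carbon of ring A being ortho/para to three oxygens against two in ring B, by six- against five-membered closure and by the mildness of the mixed anhydride, while the two carbons ortho to O1 are equivalent, so only the 6-geranyl isomer can form. The ketene is held cold and dilute against dimerisation and Claisen-type opening, and the flavanone appears only after the lamp is off, so it is never irradiated.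

Step 12
Reactants: 20 (2S)-2-[3,5-bis(methoxymethoxy)phenyl]-6-geranyl-5,7-bis(methoxymethoxy)-2,3-dihydro-4H-chromen-4-one
Product: 21 Schizolaenone C, (2S)-2-(3,5-dihydroxyphenyl)-6-geranyl-5,7-dihydroxy-2,3-dihydro-4H-chromen-4-one
Conditions: HCl (1.25 M in MeOH), 23 → 40 °C
Reagents that add atoms: none
Why: Acid-catalysed transacetalisation of the four aryl MOM ethers to dimethoxymethane in methanol; flavanones racemise by base-induced ring opening and should hold under dilute acid, and the low temperature is meant to spare the geranyl chain.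

## Compound list

1 | phloroglucinol (benzene-1,3,5-triol) | Oc1cc(O)cc(O)c1 | starting material
2 | 5-(triisopropylsilyloxy)benzene-1,3-diol | Oc1cc(O)cc(O[Si](C(C)C)(C(C)C)C(C)C)c1 | intermediate
3 | [3,5-bis(methoxymethoxy)phenoxy]triisopropylsilane | COCOc1cc(OCOC)cc(O[Si](C(C)C)(C(C)C)C(C)C)c1 | intermediate
4 | geranyl bromide, (2E)-1-bromo-3,7-dimethylocta-2,6-diene | CC(C)=CCC/C(C)=C/CBr | starting material
5 | 2,6-bis(methoxymethoxy)-4-(triisopropylsilyloxy)phenyllithium | [Li]c1c(OCOC)cc(O[Si](C(C)C)(C(C)C)C(C)C)cc1OCOC | intermediate (not isolated)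
6 | triisopropyl[4-geranyl-3,5-bis(methoxymethoxy)phenoxy]silane | CC(C)=CCC/C(C)=C/Cc1c(OCOC)cc(O[Si](C(C)C)(C(C)C)C(C)C)cc1OCOC | intermediate
7 | 4-geranyl-3,5-bis(methoxymethoxy)phenol | CC(C)=CCC/C(C)=C/Cc1c(OCOC)cc(O)cc1OCOC | intermediate
8 | 5-bromoresorcinol (5-bromobenzene-1,3-diol) | Oc1cc(O)cc(Br)c1 | starting material
9 | 1-bromo-3,5-bis(methoxymethoxy)benzene | COCOc1cc(Br)cc(OCOC)c1 | intermediate
10 | dimethyl oxalate | COC(=O)C(=O)OC | starting material
11 | 3,5-bis(methoxymethoxy)phenyllithium | [Li]c1cc(OCOC)cc(OCOC)c1 | intermediate (not isolated)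
12 | methyl 2-[3,5-bis(methoxymethoxy)phenyl]-2-oxoacetate | COC(=O)C(=O)c1cc(OCOC)cc(OCOC)c1 | intermediate
13 | methyl (2S)-2-[3,5-bis(methoxymethoxy)phenyl]-2-hydroxyacetate | COC(=O)[C@@H](O)c1cc(OCOC)cc(OCOC)c1 | intermediate
14 | methyl (2R)-2-[3,5-bis(methoxymethoxy)phenyl]-2-[4-geranyl-3,5-bis(methoxymethoxy)phenoxy]acetate | CC(C)=CCC/C(C)=C/Cc1c(OCOC)cc(O[C@@H](C(=O)OC)c2cc(OCOC)cc(OCOC)c2)cc1OCOC | intermediate
15 | (2R)-2-[3,5-bis(methoxymethoxy)phenyl]-2-[4-geranyl-3,5-bis(methoxymethoxy)phenoxy]acetic acid | CC(C)=CCC/C(C)=C/Cc1c(OCOC)cc(O[C@@H](C(=O)O)c2cc(OCOC)cc(OCOC)c2)cc1OCOC | intermediate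
16 | (2R)-2-[3,5-bis(methoxymethoxy)phenyl]-2-[4-geranyl-3,5-bis(methoxymethoxy)phenoxy]acetyl chloride | CC(C)=CCC/C(C)=C/Cc1c(OCOC)cc(O[C@@H](C(=O)Cl)c2cc(OCOC)cc(OCOC)c2)cc1OCOC | intermediate (not isolated)
17 | (3R)-1-diazo-3-[3,5-bis(methoxymethoxy)phenyl]-3-[4-geranyl-3,5-bis(methoxymethoxy)phenoxy]propan-2-one | CC(C)=CCC/C(C)=C/Cc1c(OCOC)cc(O[C@@H](C(=O)C=[N+]=[N-])c2cc(OCOC)cc(OCOC)c2)cc1OCOC | intermediate
18 | (3S)-3-[3,5-bis(methoxymethoxy)phenyl]-3-[4-geranyl-3,5-bis(methoxymethoxy)phenoxy]prop-1-en-1-one (ketene) | CC(C)=CCC/C(C)=C/Cc1c(OCOC)cc(O[C@@H](C=C=O)c2cc(OCOC)cc(OCOC)c2)cc1OCOC | intermediate (not isolated)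
19 | (3S)-3-[3,5-bis(methoxymethoxy)phenyl]-3-[4-geranyl-3,5-bis(methoxymethoxy)phenoxy]propanoic trifluoroacetic anhydride | CC(C)=CCC/C(C)=C/Cc1c(OCOC)cc(O[C@@H](CC(=O)OC(=O)C(F)(F)F)c2cc(OCOC)cc(OCOC)c2)cc1OCOC | intermediate (not isolated)
20 | (2S)-2-[3,5-bis(methoxymethoxy)phenyl]-6-geranyl-5,7-bis(methoxymethoxy)-2,3-dihydro-4H-chromen-4-one | CC(C)=CCC/C(C)=C/Cc1c(OCOC)cc2c(c1OCOC)C(=O)C[C@@H](c1cc(OCOC)cc(OCOC)c1)O2 | intermediate
21 | Schizolaenone C, (2S)-2-(3,5-dihydroxyphenyl)-6-geranyl-5,7-dihydroxy-2,3-dihydro-4H-chromen-4-one | CC(C)=CCC/C(C)=C/Cc1c(O)cc2c(c1O)C(=O)C[C@@H](c1cc(O)cc(O)c1)O2 | target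

## Step count and risks

Total steps: 12. Longest linear sequence: 9 steps (steps 1–4, then 8–12); the ring B branch (steps 5–7) joins at step 8.

Steps most likely to fail:

1. Step 11 (Proposed new method). The ketene may be lost to dimerisation or to traces of water before it is trapped, and acylation by the dilute mixed anhydride may be too slow or may go in part to ring B. Fallback (known chemistry, sets out from 17, returns at 20): the two bond formations are done in two isolated steps. 17 is taken through the Arndt–Eistert homologation (PhCO2Ag cat., Et3N, THF/H2O, 23 °C, dark), in which water traps the ketene, to give (3S)-3-[3,5-bis(methoxymethoxy)phenyl]-3-[4-geranyl-3,5-bis(methoxymethoxy)phenoxy]propanoic acid F1. The isolated acid is then closed with (CF3CO)2O in CH2Cl2 at 0 °C, the established ring closure of 3-aryloxypropanoic acids to chroman-4-ones, which gives 20.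

2. Step 8. Configuration may be partly lost, by ionisation of the activated benzylic alkoxyphosphonium or by enolisation of the α-aryloxy ester, and the coupling of the electron-rich phenol may be sluggish. Fallback (sets out from 15 of insufficient enantiomeric purity, returns at 15): classical resolution in place of reliance on a stereospecific substitution. 15 is crystallised with 1-phenylethylamine (which amine enantiomer and solvent give the less soluble salt of the (R)-acid is to be found by screening) as 1-phenylethylammonium (2R)-2-[3,5-bis(methoxymethoxy)phenyl]-2-[4-geranyl-3,5-bis(methoxymethoxy)phenoxy]acetate F2. The recrystallised salt is partitioned between cold aqueous KHSO4 and EtOAc to return 15.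

3. Step 12. While four MOM groups are removed, the protic acid may add a freed C5 or C7 hydroxyl (or methanol) across the geranyl double bonds. Fallback (sets out from 20, returns at 21): a two-stage, non-protic unmasking. Et3SiOTf/2,2′-bipyridyl (CH2Cl2, 0 °C) exchanges each aryl MOM ether for an aryl triethylsilyl ether and gives (2S)-2-[3,5-bis(triethylsilyloxy)phenyl]-6-geranyl-5,7-bis(triethylsilyloxy)-2,3-dihydro-4H-chromen-4-one F3. This is desilylated with KHF2 in MeOH at 23 °C to 21.

## Further compounds

F1 | step 11 | (3S)-3-[3,5-bis(methoxymethoxy)phenyl]-3-[4-geranyl-3,5-bis(methoxymethoxy)phenoxy]propanoic acid | CC(C)=CCC/C(C)=C/Cc1c(OCOC)cc(O[C@@H](CC(=O)O)c2cc(OCOC)cc(OCOC)c2)cc1OCOC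
F2 | step 8 | 1-phenylethylammonium (2R)-2-[3,5-bis(methoxymethoxy)phenyl]-2-[4-geranyl-3,5-bis(methoxymethoxy)phenoxy]acetate (amine as a single enantiomer, drawn without its configuration) | CC(C)=CCC/C(C)=C/Cc1c(OCOC)cc(O[C@@H](C([O-])=O)c2cc(OCOC)cc(OCOC)c2)cc1OCOC.CC([NH3+])c1ccccc1
F3 | step 12 | (2S)-2-[3,5-bis(triethylsilyloxy)phenyl]-6-geranyl-5,7-bis(triethylsilyloxy)-2,3-dihydro-4H-chromen-4-one | CC(C)=CCC/C(C)=C/Cc1c(O[Si](CC)(CC)CC)cc2c(c1O[Si](CC)(CC)CC)C(=O)C[C@@H](c1cc(O[Si](CC)(CC)CC)cc(O[Si](CC)(CC)CC)c1)O2
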